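The closed, stirred vessel held a racemate of Za and Zb with the single-handed catalyst Zd under Zf at constant pressure, and I needed the excess of Zb over Za in the new flask.

the same everywhere: Za 0.21 M; Zb 0.21 M; Zf 32 mM (held)

| flask | Zd | remark | time |
|---|---|---|---|
| amber | 10 mM | run made earlier |  |
| violet | 42 mM | run made earlier |  |
| flask | 21 mM |  | 3.0 min |

| run | time / min | Zb / % | Za / % |
|---|---|---|---|
| amber | 0.333 | 49.9 | 32.4 |
| amber | 0.833 | 46.7 | 10.9 |
| amber | 1.50 | 44.0 | 1.4 |
| amber | 2.50 | 45.3 | 1.5 |
| amber | 4.00 | 44.6 | 1.7 |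
| violet | 0.667 | 46.7 | 13.2 |
| violet | 1.33 | 41.5 | 0 |
| violet | 2.00 | 39.2 | 0.4 |
| violet | 3.00 | 37.6 | 0 |
| violet | 4.00 | 37.5 | 0.3 |

(standard deviation of a reading: 0.5 percentage points)

- Zd is single-handed; Za and Zb are mirror images of each other, charged as a racemate, each of them at the stated concentration
- at the start none of Zf is in solution

- whether the excess of Zb over Za among what is left of the two reaches 98% by 3.0 min (yes / no)
- the highest excess of Zb over Za among what is left of the two up to 3.0 min

If both enantiomers are lost at first order through the same catalyst, dividing one rate by the other and integrating gives Λ = (s minus one)·x. Here Λ is the logarithm of Zb over Za, x the logarithm of Zb charged over Zb present, and the excess is the hyperbolic tangent of half Λ. Amber's last three readings gave x = 0.114 and s = 30.7, the selectivity factor, the fixed ratio of the two first-order loss rates. Violet's last two gave x = 0.286, and a power law in Zd put the flask at 0.183. So I reckoned Λ = 5.44, above the 4.60 that 98% requires, an excess of 99.1%. One number served provided the flask stalled in time: amber's Zb readings levelled off from 1.50 min, violet's from 3.00 min.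

The forecast also said yes, with a top of 98.1% (96.8% to 99.2%), lower than my 99.1%: “It is a very close call, leaning slightly to yes”.

The flask gave yes, with a top of 99.4%.

    Zd + Za ⇌ Zj (K = 10.0 M⁻¹, k = 690 M⁻¹ s⁻¹)
    Zd + Zb ⇌ Zk (K = 1.40 M⁻¹, k = 24.0 M⁻¹ s⁻¹)
    Zc + Zj → Zd + Zg (k = 390 M⁻¹ s⁻¹)
    Zc + Zk → Zd + Zh (k = 82.0 M⁻¹ s⁻¹)
    Zg ⇌ Zh (k = 0.0110 s⁻¹)
    Zd → Ze (k = 0.0670 s⁻¹)
    Zf ⇌ Zc, rate k7*(csat - [Zc]) (kL = 0.130 s⁻¹)

At the flask's Zb of 41.7%, s gives Λ = 5.39, against 5.82 from the flask's Zb and Za. In the run with twice the Za, the end excess of 93.7%, taken through s, puts Zb by estimate at 87.1% of its charge. In the flask, the half-life of Zd by the step to Ze alone is 10.3 s, short against the 3.0 min allowed. At 3.00 min Ze holds >99.9% of the catalyst charged.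

(All runs stem from a simulated flask from invented constants, and the scatter is random.)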